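The cyclohexene is cut between its ring CH2 (C1) and its carbinol carbon (C2). A Lewis-acid type 2 carbonyl-ene reaction closes that ring: the formyl carbon of a 3-alkyl-4-formylbutenolide (future C2, held cis to C10 on the C3=C4 bond of the later dihydrofuran) is attacked by the methylene terminus of an isopropenyl group on C10. One operation forms C1–C2, sets the C2 hydroxyl and leaves an exocyclic methylene at C11, ready for radical hydroalkylation to the methyl/homoprenyl quaternary centre. The step exploits the 1,3-relationship of the C2 hydroxyl and the methyl-bearing C11 in the six-membered ring; the precursor carries only the C10 stereocentre.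

Key step: step 7

Remark (labels and assumptions): C1 = ring CH2; C2 = carbinol carbon; C3=C4 = ring-fusion alkene; C5 = O–CH bearing the 2-oxopropyl group; C9 = first side-chain carbon on C10; C10 = ring CH bearing that chain; C11 = quaternary carbon; C18 = ring OCH2. Compounds 1, 2, 4, 6, 14, 16, 19, 24 and 26 are taken as purchasable.

Step 1
Reactants: 1 2-[(tert-butyldiphenylsilyl)oxy]acetaldehyde; 2 methyl (triphenylphosphoranylidene)acetate
Product: 3 methyl (2E)-4-[(tert-butyldiphenylsilyl)oxy]but-2-enoate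
Conditions: CH2Cl2, rt
Reagents that add atoms: none
Why: Wittig olefination with a stabilised ylide should give the (E)-enoate needed as the conjugate acceptor.

Step 2
Reactants: 3 methyl (2E)-4-[(tert-butyldiphenylsilyl)oxy]but-2-enoate; 4 4,4,5,5-tetramethyl-2-(prop-1-en-2-yl)-1,3,2-dioxaborolane (isopropenylboronic acid pinacol ester)
Product: 5 methyl (3S)-3-{[(tert-butyldiphenylsilyl)oxy]methyl}-4-methylpent-4-enoate
Conditions: [Rh(cod)OH]2 (cat.), (R)-BINAP, dioxane/H2O, 40 °C
Reagents that add atoms: none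
Why: Hayashi–Miyaura asymmetric 1,4-addition of the alkenylboron reagent sets C10; the BINAP antipode is the one that delivers the (3S)-ester, written as (R)-BINAP on the usual facial model for (E)-acceptors.

Step 3
Reactants: 5 methyl (3S)-3-{[(tert-butyldiphenylsilyl)oxy]methyl}-4-methylpent-4-enoate; 6 2,2-dimethyl-1,3-dioxan-5-one
Product: 7 methyl (3S)-3-{[(tert-butyldiphenylsilyl)oxy]methyl}-2-(5-hydroxy-2,2-dimethyl-1,3-dioxan-5-yl)-4-methylpent-4-enoate (both C2 epimers)
Conditions: LiN(i-Pr)2, THF, −78 °C; then 6; AcOH quench at −78 °C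
Reagents that add atoms: none
Why: Aldol addition of the ester lithium enolate to the reactive symmetric ketone brings in C3 with both CH2O arms; the new α-centre is erased in step 4.

Step 4
Reactants: 7 methyl (3S)-3-{[(tert-butyldiphenylsilyl)oxy]methyl}-2-(5-hydroxy-2,2-dimethyl-1,3-dioxan-5-yl)-4-methylpent-4-enoate
Product: 9 methyl (3R)-3-{[(tert-butyldiphenylsilyl)oxy]methyl}-2-(2,2-dimethyl-1,3-dioxan-5-ylidene)-4-methylpent-4-enoate, via mesylate 8 (not isolated)
Conditions: MsCl, Et3N, CH2Cl2, 0 °C; then DBU, rt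
Reagents that add atoms: methanesulfonyl chloride, CS(=O)(=O)Cl (its atoms are kept only in 8)
Why: Mesylation and E1cB elimination toward the acidic α-hydrogen should give the tetrasubstituted enoate; the symmetric dioxane removes any alkene-geometry question (the descriptor changes by priority only).

Step 5
Reactants: 9 methyl (3R)-3-{[(tert-butyldiphenylsilyl)oxy]methyl}-2-(2,2-dimethyl-1,3-dioxan-5-ylidene)-4-methylpent-4-enoate
Product: 11 3-[(2R)-1-[(tert-butyldiphenylsilyl)oxy]-3-methylbut-3-en-2-yl]-4-(hydroxymethyl)furan-2(5H)-one, via diol ester 10 (not isolated)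
Conditions: PPTS, MeOH, 40 °C
Reagents that add atoms: none
Why: Transketalisation frees the 1,3-diol and the hydroxymethyl group cis to the ester lactonises to the butenolide, so the remaining hydroxymethyl (future C2) is necessarily cis to the C10 substituent.

Step 6
Reactants: 11 3-[(2R)-1-[(tert-butyldiphenylsilyl)oxy]-3-methylbut-3-en-2-yl]-4-(hydroxymethyl)furan-2(5H)-one
Product: 12 4-[(2R)-1-[(tert-butyldiphenylsilyl)oxy]-3-methylbut-3-en-2-yl]-5-oxo-2,5-dihydrofuran-3-carbaldehyde
Conditions: Dess–Martin periodinane, NaHCO3, CH2Cl2, 0 °C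
Reagents that add atoms: none
Why: Buffered Dess–Martin oxidation of the primary allylic alcohol should give the aldehyde without isomerising the skipped diene.

Step 7
Reactants: 12 4-[(2R)-1-[(tert-butyldiphenylsilyl)oxy]-3-methylbut-3-en-2-yl]-5-oxo-2,5-dihydrofuran-3-carbaldehyde
Product: 13 (4R,7R)-7-{[(tert-butyldiphenylsilyl)oxy]methyl}-4-hydroxy-6-methylidene-4,5,6,7-tetrahydro-2-benzofuran-1(3H)-one
Conditions: Me2AlCl, CH2Cl2, −78 → −40 °C
Reagents that add atoms: none
Why: Me2AlCl activates the aldehyde and the CH2 terminus of the isopropenyl group (C1) adds to the carbonyl carbon (C2) while an allylic hydrogen of its methyl group passes to oxygen in a six-membered array, so the C1–C2 bond, the C2 hydroxyl and the exocyclic C11=CH2 group arise together. The closest known reaction type is the Lewis-acid type 2 intramolecular carbonyl-ene (Prins-type) cyclisation of 5-methylhex-5-enals to 3-methylenecyclohexanols. The six-membered carbocycle closes by attack of an alkene terminus on an exocyclic carbonyl carbon (6-exo at the carbonyl, tether on the central ene carbon), the butenolide holding C2 and C10 cis. The new C2 stereocentre is controlled by C10: in the half-chair transition state the CH2OSi group on C10 should sit pseudoaxial to avoid allylic strain with the lactone carbonyl carbon on C4, and the complexed oxygen pseudoaxial as hydrogen transfer demands, which places the hydroxyl trans to the C10 substituent (R at C2). The step needs the ene course to win over loss of a ring proton from a free C11 cation and over dehydration; Me2AlCl (it removes the proton as methane) and the electron-poor butenolide, which disfavours ionisation at C2, should secure this, and the three-atom tether allows only the C1–C2 mode.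

Step 8
Reactants: 13 (4R,7R)-7-{[(tert-butyldiphenylsilyl)oxy]methyl}-4-hydroxy-6-methylidene-4,5,6,7-tetrahydro-2-benzofuran-1(3H)-one; 14 acrolein
Product: 15 3-[(4R,6S,7R)-7-{[(tert-butyldiphenylsilyl)oxy]methyl}-4-hydroxy-6-methyl-1-oxo-1,3,4,5,6,7-hexahydro-2-benzofuran-6-yl]propanal
Conditions: Fe(acac)3 (cat.), PhSiH3, EtOH/ethylene glycol, 60 °C
Reagents that add atoms: none
Why: Metal-hydride hydrogen-atom transfer to the 1,1-disubstituted alkene gives the tertiary C11 radical, which should add to acrolein (Giese reaction) anti to the pseudoaxial C10 substituent, placing the new chain trans to it and the methyl cis (S at C11).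

Step 9
Reactants: 15 3-[(4R,6S,7R)-7-{[(tert-butyldiphenylsilyl)oxy]methyl}-4-hydroxy-6-methyl-1-oxo-1,3,4,5,6,7-hexahydro-2-benzofuran-6-yl]propanal; 16 isopropyltriphenylphosphonium iodide
Product: 17 (4R,6S,7R)-7-{[(tert-butyldiphenylsilyl)oxy]methyl}-4-hydroxy-6-methyl-6-(4-methylpent-3-en-1-yl)-4,5,6,7-tetrahydro-2-benzofuran-1(3H)-one
Conditions: n-BuLi, THF, 0 °C (ylide, excess); then 15 added at −78 → 0 °C
Reagents that add atoms: none
Why: Wittig olefination with the non-stabilised isopropylidene ylide completes the homoprenyl chain; the aldehyde should react faster than the lactone or the acidic butenolide CH2 at low temperature.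

Step 10
Reactants: 17 (4R,6S,7R)-7-{[(tert-butyldiphenylsilyl)oxy]methyl}-4-hydroxy-6-methyl-6-(4-methylpent-3-en-1-yl)-4,5,6,7-tetrahydro-2-benzofuran-1(3H)-one
Product: 18 (4R,6S,7R)-7-{[(tert-butyldiphenylsilyl)oxy]methyl}-6-methyl-6-(4-methylpent-3-en-1-yl)-1,3,4,5,6,7-hexahydro-2-benzofuran-1,4-diol (lactol, both C1 epimers)
Conditions: i-Bu2AlH, CH2Cl2, −78 °C; aqueous KNaC4H4O6 work-up
Reagents that add atoms: none
Why: Partial reduction of the butenolide at low temperature should stop at the lactol, a masked C5 aldehyde with the C18 hydroxyl; a neutral work-up avoids dehydration to a furan.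

Step 11
Reactants: 18 lactol from step 10; 19 1-(triphenylphosphoranylidene)propan-2-one
Product: 21 1-[(1S,4R,6S,7R)-7-{[(tert-butyldiphenylsilyl)oxy]methyl}-4-hydroxy-6-methyl-6-(4-methylpent-3-en-1-yl)-1,3,4,5,6,7-hexahydro-2-benzofuran-1-yl]propan-2-one, via hydroxy dienone 20 (not isolated)
Conditions: toluene, 80 °C; then DBU (cat.), rt
Reagents that add atoms: none
Why: Wittig reaction on the open hydroxy-enal form, then reversible 5-exo-trig oxa-Michael addition of the C18 hydroxyl, should close the 2,5-dihydrofuran with the 2-oxopropyl group on the face opposite the pseudoaxial C10 substituent (thermodynamic control, S at C5).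

Step 12
Reactants: 21 silyl ether from step 11
Product: 22 1-[(1S,4R,6S,7R)-4-hydroxy-7-(hydroxymethyl)-6-methyl-6-(4-methylpent-3-en-1-yl)-1,3,4,5,6,7-hexahydro-2-benzofuran-1-yl]propan-2-one
Conditions: Bu4NF, AcOH, THF, rt
Reagents that add atoms: none
Why: Buffered fluoride desilylation frees the primary C9 alcohol; any retro-oxa-Michael opening re-closes to the same thermodynamic C5 epimer.

Step 13
Reactants: 22 diol from step 12
Product: 23 (1S,4R,6S,7R)-4-hydroxy-6-methyl-6-(4-methylpent-3-en-1-yl)-1-(2-oxopropyl)-1,3,4,5,6,7-hexahydro-2-benzofuran-7-carbaldehyde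
Conditions: TEMPO (cat.), PhI(OAc)2, CH2Cl2, rt
Reagents that add atoms: none
Why: Oxoammonium oxidation is selective for the primary alcohol over the hindered secondary allylic one and is neutral enough to keep the β,γ-unsaturated aldehyde from epimerising; the aldehyde is used at once.

Step 14
Reactants: 23 aldehyde from step 13; 24 2-(dichloromethyl)-4,4,5,5-tetramethyl-1,3,2-dioxaborolane
Product: 25 1-[(1S,4R,6S,7R)-4-hydroxy-6-methyl-6-(4-methylpent-3-en-1-yl)-7-[(E)-2-(4,4,5,5-tetramethyl-1,3,2-dioxaborolan-2-yl)ethenyl]-1,3,4,5,6,7-hexahydro-2-benzofuran-1-yl]propan-2-one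
Conditions: CrCl2, LiI, THF, rt
Reagents that add atoms: none
Why: Takai–Utimoto boron olefination adds C8 as an (E)-alkenylboronate and should leave the methyl ketone and the free hydroxyl untouched.

Step 15
Reactants: 25 alkenylboronate from step 14; 26 3-methylbut-2-enoic acid
Product: 27 neovibsanin I
Conditions: Cu(OAc)2 (cat.), Et3N, 4 Å molecular sieves, O2, CH2Cl2, rt
Reagents that add atoms: none
Why: Chan–Lam-type oxidative C–O coupling of the alkenylboronate with the carboxylic acid should give the enol ester with retention of the (E)-geometry.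

Compound list
1 | 2-[(tert-butyldiphenylsilyl)oxy]acetaldehyde | O=CCO[Si](c1ccccc1)(c1ccccc1)C(C)(C)C | starting material
2 | methyl (triphenylphosphoranylidene)acetate | COC(=O)C=P(c1ccccc1)(c1ccccc1)c1ccccc1 | starting material
3 | methyl (2E)-4-[(tert-butyldiphenylsilyl)oxy]but-2-enoate | COC(=O)/C=C/CO[Si](c1ccccc1)(c1ccccc1)C(C)(C)C | intermediate
4 | 4,4,5,5-tetramethyl-2-(prop-1-en-2-yl)-1,3,2-dioxaborolane | CC(=C)B1OC(C)(C)C(C)(C)O1 | starting material
5 | methyl (3S)-3-{[(tert-butyldiphenylsilyl)oxy]methyl}-4-methylpent-4-enoate | COC(=O)C[C@H](CO[Si](c1ccccc1)(c1ccccc1)C(C)(C)C)C(C)=C | intermediate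
6 | 2,2-dimethyl-1,3-dioxan-5-one | CC1(C)OCC(=O)CO1 | starting material
7 | methyl (3S)-3-{[(tert-butyldiphenylsilyl)oxy]methyl}-2-(5-hydroxy-2,2-dimethyl-1,3-dioxan-5-yl)-4-methylpent-4-enoate (C2 epimers) | COC(=O)C([C@H](CO[Si](c1ccccc1)(c1ccccc1)C(C)(C)C)C(C)=C)C1(O)COC(C)(C)OC1 | intermediate
8 | methanesulfonate of 7 (formed in the flask) | COC(=O)C([C@H](CO[Si](c1ccccc1)(c1ccccc1)C(C)(C)C)C(C)=C)C1(OS(C)(=O)=O)COC(C)(C)OC1 | intermediate
9 | methyl (3R)-3-{[(tert-butyldiphenylsilyl)oxy]methyl}-2-(2,2-dimethyl-1,3-dioxan-5-ylidene)-4-methylpent-4-enoate | COC(=O)C(=C1COC(C)(C)OC1)[C@H](CO[Si](c1ccccc1)(c1ccccc1)C(C)(C)C)C(C)=C | intermediate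
10 | methyl (3R)-3-{[(tert-butyldiphenylsilyl)oxy]methyl}-2-(1,3-dihydroxypropan-2-ylidene)-4-methylpent-4-enoate (formed in the flask) | COC(=O)C(=C(CO)CO)[C@H](CO[Si](c1ccccc1)(c1ccccc1)C(C)(C)C)C(C)=C | intermediate
11 | 3-[(2R)-1-[(tert-butyldiphenylsilyl)oxy]-3-methylbut-3-en-2-yl]-4-(hydroxymethyl)furan-2(5H)-one | O=C1OCC(CO)=C1[C@H](CO[Si](c1ccccc1)(c1ccccc1)C(C)(C)C)C(C)=C | intermediate
12 | 4-[(2R)-1-[(tert-butyldiphenylsilyl)oxy]-3-methylbut-3-en-2-yl]-5-oxo-2,5-dihydrofuran-3-carbaldehyde | O=C1OCC(C=O)=C1[C@H](CO[Si](c1ccccc1)(c1ccccc1)C(C)(C)C)C(C)=C | intermediate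
13 | (4R,7R)-7-{[(tert-butyldiphenylsilyl)oxy]methyl}-4-hydroxy-6-methylidene-4,5,6,7-tetrahydro-2-benzofuran-1(3H)-one | O=C1OCC2=C1[C@H](CO[Si](c1ccccc1)(c1ccccc1)C(C)(C)C)C(=C)C[C@H]2O | intermediate
14 | acrolein | C=CC=O | starting material
15 | 3-[(4R,6S,7R)-7-{[(tert-butyldiphenylsilyl)oxy]methyl}-4-hydroxy-6-methyl-1-oxo-1,3,4,5,6,7-hexahydro-2-benzofuran-6-yl]propanal | O=C1OCC2=C1[C@H](CO[Si](c1ccccc1)(c1ccccc1)C(C)(C)C)[C@@](C)(CCC=O)C[C@H]2O | intermediate
16 | isopropyltriphenylphosphonium iodide | CC(C)[P+](c1ccccc1)(c1ccccc1)c1ccccc1.[I-] | starting material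
17 | (4R,6S,7R)-7-{[(tert-butyldiphenylsilyl)oxy]methyl}-4-hydroxy-6-methyl-6-(4-methylpent-3-en-1-yl)-4,5,6,7-tetrahydro-2-benzofuran-1(3H)-one | O=C1OCC2=C1[C@H](CO[Si](c1ccccc1)(c1ccccc1)C(C)(C)C)[C@@](C)(CCC=C(C)C)C[C@H]2O | intermediate
18 | (4R,6S,7R)-7-{[(tert-butyldiphenylsilyl)oxy]methyl}-6-methyl-6-(4-methylpent-3-en-1-yl)-1,3,4,5,6,7-hexahydro-2-benzofuran-1,4-diol (lactol, C1 epimers) | OC1OCC2=C1[C@H](CO[Si](c1ccccc1)(c1ccccc1)C(C)(C)C)[C@@](C)(CCC=C(C)C)C[C@H]2O | intermediate
19 | 1-(triphenylphosphoranylidene)propan-2-one | CC(=O)C=P(c1ccccc1)(c1ccccc1)c1ccccc1 | starting material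
20 | (3E)-4-[(3R,5S,6R)-6-{[(tert-butyldiphenylsilyl)oxy]methyl}-3-hydroxy-2-(hydroxymethyl)-5-methyl-5-(4-methylpent-3-en-1-yl)cyclohex-1-en-1-yl]but-3-en-2-one (formed in the flask) | OCC1=C(/C=C/C(C)=O)[C@H](CO[Si](c2ccccc2)(c2ccccc2)C(C)(C)C)[C@@](C)(CCC=C(C)C)C[C@H]1O | intermediate
21 | 1-[(1S,4R,6S,7R)-7-{[(tert-butyldiphenylsilyl)oxy]methyl}-4-hydroxy-6-methyl-6-(4-methylpent-3-en-1-yl)-1,3,4,5,6,7-hexahydro-2-benzofuran-1-yl]propan-2-one | CC(=O)C[C@@H]1OCC2=C1[C@H](CO[Si](c1ccccc1)(c1ccccc1)C(C)(C)C)[C@@](C)(CCC=C(C)C)C[C@H]2O | intermediate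
22 | 1-[(1S,4R,6S,7R)-4-hydroxy-7-(hydroxymethyl)-6-methyl-6-(4-methylpent-3-en-1-yl)-1,3,4,5,6,7-hexahydro-2-benzofuran-1-yl]propan-2-one | CC(=O)C[C@@H]1OCC2=C1[C@H](CO)[C@@](C)(CCC=C(C)C)C[C@H]2O | intermediate
23 | (1S,4R,6S,7R)-4-hydroxy-6-methyl-6-(4-methylpent-3-en-1-yl)-1-(2-oxopropyl)-1,3,4,5,6,7-hexahydro-2-benzofuran-7-carbaldehyde | CC(=O)C[C@@H]1OCC2=C1[C@H](C=O)[C@@](C)(CCC=C(C)C)C[C@H]2O | intermediate
24 | 2-(dichloromethyl)-4,4,5,5-tetramethyl-1,3,2-dioxaborolane | ClC(Cl)B1OC(C)(C)C(C)(C)O1 | starting material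
25 | 1-[(1S,4R,6S,7R)-4-hydroxy-6-methyl-6-(4-methylpent-3-en-1-yl)-7-[(E)-2-(4,4,5,5-tetramethyl-1,3,2-dioxaborolan-2-yl)ethenyl]-1,3,4,5,6,7-hexahydro-2-benzofuran-1-yl]propan-2-one | CC(=O)C[C@@H]1OCC2=C1[C@H](/C=C/B3OC(C)(C)C(C)(C)O3)[C@@](C)(CCC=C(C)C)C[C@H]2O | intermediate
26 | 3-methylbut-2-enoic acid | CC(C)=CC(=O)O | starting material
27 | neovibsanin I | CC(=O)C[C@@H]1OCC2=C1[C@H](/C=C/OC(=O)C=C(C)C)[C@@](C)(CCC=C(C)C)C[C@H]2O | target

Total step count: 15. Longest linear sequence: 15 steps (1 → 27).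

Steps most likely to fail

Step 7. The cyclisation may turn stepwise: a free tertiary cation at C11 could lose a ring proton (from C1 or C10) instead of a methyl proton, and the resulting ring dienols could dehydrate to an arene. Facial selectivity at C2 may also erode. The fallback sets out from 12 and traps the cation with halide instead of relying on the ene hydrogen transfer. A bromo-Prins cyclisation (SnBr4, CH2Cl2, −78 °C) should give the tertiary bromide (4R,7R)-6-bromo-7-{[(tert-butyldiphenylsilyl)oxy]methyl}-4-hydroxy-6-methyl-4,5,6,7-tetrahydro-2-benzofuran-1(3H)-one F1, still by C1–C2 bond formation. Its C11 radical (Bu3SnH, AIBN, excess acrolein 14, benzene, 80 °C; tin-mediated Giese reaction) then adds to acrolein, and the route is rejoined at 15.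

Step 8. The metal hydride may move the exocyclic double bond into the ring before the radical is captured, acrolein may be reduced or oligomerised, and the acceptor may approach C11 with poor facial selectivity. The fallback sets out from 13 and replaces the conjugate addition by a manganese/nickel dual-catalytic Markovnikov hydroalkylation with an alkyl iodide (Mn(dpm)3, Ni(acac)2, PhSiH3, 2-(2-iodoethyl)-1,3-dioxolane). This should give the acetal (4R,6S,7R)-7-{[(tert-butyldiphenylsilyl)oxy]methyl}-6-[2-(1,3-dioxolan-2-yl)ethyl]-4-hydroxy-6-methyl-4,5,6,7-tetrahydro-2-benzofuran-1(3H)-one F2. Hydrolysis of the acetal (PPTS, acetone/H2O) returns to 15.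

Step 15. Transmetalation of the hindered pinacol boronate to copper may be slow, so that protodeboronation or O-alkenylation of the free C2 hydroxyl competes. The fallback sets out from 23 and uses a halide-based C–O coupling instead of the oxidative boron coupling. Takai iodo-olefination (CrCl2, CHI3, THF) should give the vinyl iodide 1-[(1S,4R,6S,7R)-4-hydroxy-7-[(E)-2-iodoethenyl]-6-methyl-6-(4-methylpent-3-en-1-yl)-1,3,4,5,6,7-hexahydro-2-benzofuran-1-yl]propan-2-one F3. Ullmann-type coupling with acid 26 (CuI, 3,4,7,8-tetramethyl-1,10-phenanthroline, Cs2CO3, toluene, 80 °C) then arrives at 27 with the (E)-geometry kept.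

Further compounds
F1 | step 7 | (4R,7R)-6-bromo-7-{[(tert-butyldiphenylsilyl)oxy]methyl}-4-hydroxy-6-methyl-4,5,6,7-tetrahydro-2-benzofuran-1(3H)-one (C6 epimers) | O=C1OCC2=C1[C@H](CO[Si](c1ccccc1)(c1ccccc1)C(C)(C)C)C(C)(Br)C[C@H]2O
F2 | step 8 | (4R,6S,7R)-7-{[(tert-butyldiphenylsilyl)oxy]methyl}-6-[2-(1,3-dioxolan-2-yl)ethyl]-4-hydroxy-6-methyl-4,5,6,7-tetrahydro-2-benzofuran-1(3H)-one | O=C1OCC2=C1[C@H](CO[Si](c1ccccc1)(c1ccccc1)C(C)(C)C)[C@@](C)(CCC1OCCO1)C[C@H]2O
F3 | step 15 | 1-[(1S,4R,6S,7R)-4-hydroxy-7-[(E)-2-iodoethenyl]-6-methyl-6-(4-methylpent-3-en-1-yl)-1,3,4,5,6,7-hexahydro-2-benzofuran-1-yl]propan-2-one | CC(=O)C[C@@H]1OCC2=C1[C@H](/C=C/I)[C@@](C)(CCC=C(C)C)C[C@H]2O
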